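**Plan**

Target: 23-(furan-2-yl)tricosa-5,7-diynoic acid (C1 = CO2H, diyne C5–C8, saturated chain C9–C23, furan ring on C23). It has no stereocentre and no stereogenic double bond, so no stereochemistry has to be set.
Retrosynthetic cuts, in order: the methyl ester at C1; C8–C9 (sp diyne terminus to the first CH2 of the C9–C23 chain); C6–C7 (sp–sp) of the diyne; C23–C2 of the furan ring.
Enabling feature: C9 is an unactivated primary carbon and C8 an sp carbon, so both can serve as electrophiles and be joined reductively. C9 is the α-carbon of 16-(furan-2-yl)hexadecanoic acid, whose carboxyl leaves as CO2 from a redox-active ester to give a primary radical; C8 is the C–Br carbon of a 1-bromo-1,3-diyne. The furan ring lies fourteen CH2 groups beyond C9 and offers the radical no cyclisation path.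
Forward order: furan C2 is alkylated with the C16 bromo acid and the acid is converted to its N-hydroxyphthalimide ester. Separately the C1–C6 alkynoate and a C7–C8 silyl bromoalkyne are joined at C6–C7 and silicon is exchanged for bromine. The halves are united at C8–C9 by nickel-catalysed decarboxylative cross-electrophile coupling, and the ester is hydrolysed last.

Key step: step 5

Assumption: the 1-bromo-1,3-diyne ester is taken to survive for some hours in cold solution in the dark; it is made immediately before the coupling and never stored neat.

**Route**

Step 1
Reactants: 1 furan; 2 16-bromohexadecanoic acid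
Product: 6 16-(furan-2-yl)hexadecanoic acid, via 2-furyllithium 3 (not isolated), via lithium 16-bromohexadecanoate 4 (not isolated), via lithium 16-(furan-2-yl)hexadecanoate 5 (not isolated)
Conditions: 1 (3 equiv), n-BuLi (2.2 equiv), THF, 0 °C; then 2, THF/DMPU, −78 °C → rt; dilute aq. HCl to pH 4, 0 °C
Reagents that add atoms: n-butyllithium, [Li]CCCC (its lithium is found only in the non-isolated 3, 4 and 5; no atom of it remains in 6)
Why: SN2 alkylation of C2-lithiated furan by a primary alkyl bromide: furan is lithiated only at C2, the first equivalent of 3 converts the acid into its poorly electrophilic lithium carboxylate 4, and the second equivalent displaces the remote primary bromide.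

Step 2
Reactants: 6 16-(furan-2-yl)hexadecanoic acid
Product: 7 1,3-dioxoisoindolin-2-yl 16-(furan-2-yl)hexadecanoate
Conditions: N-hydroxyphthalimide (1.1 equiv), N,N'-diisopropylcarbodiimide (1.1 equiv), DMAP (0.1 equiv), CH2Cl2, rt
Reagents that add atoms: N-hydroxyphthalimide, O=C1c2ccccc2C(=O)N1O
Why: Steglich-type carbodiimide esterification, in which the activated acid is transferred by DMAP to the N–O oxygen of N-hydroxyphthalimide under neutral conditions that leave the acid-sensitive furan untouched, giving the redox-active ester needed for radical decarboxylation.

Step 3
Reactants: 8 methyl hex-5-ynoate; 9 (bromoethynyl)triisopropylsilane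
Product: 10 methyl 8-(triisopropylsilyl)octa-5,7-diynoate
Conditions: CuCl (5 mol%), NH2OH·HCl (0.3 equiv), 30% aq. n-BuNH2, CH2Cl2, 0 °C → rt
Reagents that add atoms: none
Why: Cadiot–Chodkiewicz coupling, in which the copper acetylide of 8 (monovalent copper, kept reduced by hydroxylamine) attacks the C–Br carbon of 9 to form the C6–C7 sp–sp bond as the unsymmetrical diyne, with the bulky silyl group capping C8 and the methyl ester tolerating the brief, cold amine medium.

Step 4
Reactants: 10 methyl 8-(triisopropylsilyl)octa-5,7-diynoate
Product: 12 methyl 8-bromoocta-5,7-diynoate, via silver diynylide 11 (not isolated)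
Conditions: AgF (1.2 equiv), MeCN, rt, dark; then NBS (1.2 equiv), rt; short silica plug, kept as a cold solution
Reagents that add atoms: AgF, [Ag+].[F-] (silver of the non-isolated 11 only); N-bromosuccinimide, O=C1CCC(=O)N1Br (the bromine of 12)
Why: One-pot desilylative bromination, established for triisopropylsilyl alkynes: fluoride cleaves the C(sp)–Si bond to give the silver diynylide 11, which NBS brominates at C8 without affecting the methyl ester.

Step 5
Reactants: 7 1,3-dioxoisoindolin-2-yl 16-(furan-2-yl)hexadecanoate; 12 methyl 8-bromoocta-5,7-diynoate
Product: 13 methyl 23-(furan-2-yl)tricosa-5,7-diynoate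
Conditions: NiBr2(dme) (10 mol%), 4,4'-di-tert-butyl-2,2'-bipyridine (10 mol%), Mn powder (2 equiv), LiBr (1 equiv), NMP, 0 °C → rt, 12 (1.5 equiv) added slowly, dark
Reagents that add atoms: none
Why: Proposed new method: zerovalent nickel, formed from NiBr2(dme), the bipyridine and Mn, should insert into the C(sp)–Br bond of 12 to give a diynylnickel bromide (divalent nickel), while one-electron reduction of 7 by low-valent nickel or Mn cleaves its N–O bond and, after loss of CO2, releases the primary 15-(furan-2-yl)pentadecyl radical; capture of this radical at nickel and reductive elimination from the resulting trivalent alkyl(diynyl)nickel species forms the C8–C9 bond, and Mn returns the monovalent nickel bromide to the zerovalent state. The closest known reaction type is the nickel-catalysed reductive decarboxylative alkynylation of N-hydroxyphthalimide esters with 1-bromoalkynes, a cross-electrophile coupling that forms C(sp3)–C(sp) bonds from primary alkyl esters; what is new is the conjugated 1-bromo-1,3-diyne as the C(sp) partner. No ring is closed and no stereocentre is created. The step needs cross-coupling to win over homocoupling and the new bond to form at C8 only: the two electrophiles are activated by different elementary steps (two-electron oxidative addition at C–Br, one-electron reduction of the redox-active ester), the bromine marks C8 as the single site of oxidative addition, and the nickel-bound sp carbon cannot transpose as a propargyl or allenyl system would. The radical has no intramolecular outlet because the furan ring lies fourteen CH2 groups beyond the radical carbon, and slow addition of 12 keeps both the diynylnickel species and the free diyne π-system dilute, which should suppress tetrayne formation and radical addition to the diyne. The methyl ester and the 2-alkylfuran are inert to Mn, LiBr and low-valent nickel at or below room temperature, and no strongly basic acetylide is needed next to the enolisable ester.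

Step 6
Reactants: 13 methyl 23-(furan-2-yl)tricosa-5,7-diynoate
Product: 15 23-(furan-2-yl)tricosa-5,7-diynoic acid, via lithium 23-(furan-2-yl)tricosa-5,7-diynoate 14 (not isolated)
Conditions: LiOH·H2O (3 equiv), THF/MeOH/H2O, 0 °C → rt; then dilute aq. HCl to pH 4, 0 °C, dark
Reagents that add atoms: lithium hydroxide, [Li+].[OH-] (the oxygen of the carboxyl OH; its lithium is found in the non-isolated 14)
Why: Saponification (BAc2 hydrolysis) of an unhindered methyl ester followed by cold acidification to pH 4, conditions under which neither the 2-alkylfuran nor the dialkyl-substituted diyne should react.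

**Compound list**

1 | furan | c1ccoc1 | starting material
2 | 16-bromohexadecanoic acid | OC(=O)CCCCCCCCCCCCCCCBr | starting material
3 | 2-furyllithium | [Li]c1ccco1 | intermediate
4 | lithium 16-bromohexadecanoate | [Li+].[O-]C(=O)CCCCCCCCCCCCCCCBr | intermediate
5 | lithium 16-(furan-2-yl)hexadecanoate | [Li+].[O-]C(=O)CCCCCCCCCCCCCCCc1ccco1 | intermediate
6 | 16-(furan-2-yl)hexadecanoic acid | OC(=O)CCCCCCCCCCCCCCCc1ccco1 | intermediate
7 | 1,3-dioxoisoindolin-2-yl 16-(furan-2-yl)hexadecanoate | O=C(CCCCCCCCCCCCCCCc1ccco1)ON1C(=O)c2ccccc2C1=O | intermediate
8 | methyl hex-5-ynoate | COC(=O)CCCC#C | starting material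
9 | (bromoethynyl)triisopropylsilane | CC(C)[Si](C#CBr)(C(C)C)C(C)C | starting material
10 | methyl 8-(triisopropylsilyl)octa-5,7-diynoate | COC(=O)CCCC#CC#C[Si](C(C)C)(C(C)C)C(C)C | intermediate
11 | silver diynylide, methyl 8-argentioocta-5,7-diynoate | COC(=O)CCCC#CC#C[Ag] | intermediate
12 | methyl 8-bromoocta-5,7-diynoate | COC(=O)CCCC#CC#CBr | intermediate
13 | methyl 23-(furan-2-yl)tricosa-5,7-diynoate | COC(=O)CCCC#CC#CCCCCCCCCCCCCCCCc1ccco1 | intermediate
14 | lithium 23-(furan-2-yl)tricosa-5,7-diynoate | [Li+].[O-]C(=O)CCCC#CC#CCCCCCCCCCCCCCCCc1ccco1 | intermediate
15 | 23-(furan-2-yl)tricosa-5,7-diynoic acid | O=C(O)CCCC#CC#CCCCCCCCCCCCCCCCc1ccco1 | target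

**Step count and risks**

Total steps: 6. Longest linear sequence: 4 steps (steps 1, 2, 5, 6; the branch 3, 4, 5, 6 is equally long).

Steps most likely to fail:

1. Step 5 (proposed new method). The diynylnickel species may dimerise to a tetrayne, the alkyl radical may add to the conjugated diyne instead of being captured at nickel, and the diyne product may be consumed by nickel-mediated oligomerisation faster than it forms. The fallback uses only known reactions and no radical coupling. It sets out from 6. Reduction with LiAlH4 in THF at 0 °C should give 16-(furan-2-yl)hexadecan-1-ol F1. Oxidation with Dess–Martin periodinane and NaHCO3 in CH2Cl2 should give 16-(furan-2-yl)hexadecanal F2. Seyferth–Gilbert homologation with dimethyl (1-diazo-2-oxopropyl)phosphonate and K2CO3 in MeOH should give 2-(heptadec-16-yn-1-yl)furan F3, in which the former carboxyl carbon of 6 has become C8 and the C8–C9 bond is the old C1–C2 bond of the acid. In parallel 8 is brominated (NBS, catalytic AgNO3, acetone) to methyl 6-bromohex-5-ynoate F4. A Cadiot–Chodkiewicz coupling of F3 with F4 (CuCl, NH2OH·HCl, n-BuNH2, MeOH/THF, 0 °C) forms C6–C7 and comes back to the route at 13, which goes on to step 6. If the failure proves specific to the bromodiyne, the shorter path given under step 4 serves as well.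

2. Step 4. The 1-bromo-1,3-diyne may decompose or oligomerise under light or silver while it forms and is concentrated, and cleavage of the hindered C(sp)–Si bond may stay incomplete. The fallback avoids any halodiyne and sets out from 7 and 9. The nickel-catalysed reductive decarboxylative alkynylation in its established form, with the silyl-capped 1-bromoalkyne 9 and the catalyst system of step 5, should give triisopropyl[17-(furan-2-yl)heptadec-1-yn-1-yl]silane F5. TBAF in THF should remove the silyl group to give 2-(heptadec-16-yn-1-yl)furan F3. Cadiot–Chodkiewicz coupling of F3 with methyl 6-bromohex-5-ynoate F4 (from 8 with NBS and catalytic AgNO3) then builds the diyne at C6–C7 and comes back to the route at 13.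

3. Step 1. The furyllithium may add to the lithium carboxylate (ketone formation), the long-chain lithium carboxylate may aggregate or precipitate so that displacement stalls, and E2 loss of HBr may compete. The fallback replaces furyl-anion alkylation by electrophilic acylation and sets out from 1. Friedel–Crafts acylation at C2 of the furan ring with methyl 16-chloro-16-oxohexadecanoate F6 (made from commercial 16-methoxy-16-oxohexadecanoic acid with oxalyl chloride and catalytic DMF), promoted by SnCl4 in CH2Cl2 at −20 °C, should give methyl 16-(furan-2-yl)-16-oxohexadecanoate F7. Wolff–Kishner reduction (N2H4·H2O, KOH, diethylene glycol, 130 then 200 °C) should remove the ketone oxygen and saponify the ester in the same pot, and acidification to pH 4 comes back to the route at 6.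

Further compounds
F1 | step 5 | 16-(furan-2-yl)hexadecan-1-ol | OCCCCCCCCCCCCCCCCc1ccco1
F2 | step 5 | 16-(furan-2-yl)hexadecanal | O=CCCCCCCCCCCCCCCCc1ccco1
F3 | step 5 | 2-(heptadec-16-yn-1-yl)furan | C#CCCCCCCCCCCCCCCCc1ccco1
F4 | step 5 | methyl 6-bromohex-5-ynoate | COC(=O)CCCC#CBr
F5 | step 4 | triisopropyl[17-(furan-2-yl)heptadec-1-yn-1-yl]silane | CC(C)[Si](C#CCCCCCCCCCCCCCCCc1ccco1)(C(C)C)C(C)C
F6 | step 1 | methyl 16-chloro-16-oxohexadecanoate | COC(=O)CCCCCCCCCCCCCCC(=O)Cl
F7 | step 1 | methyl 16-(furan-2-yl)-16-oxohexadecanoate | COC(=O)CCCCCCCCCCCCCCC(=O)c1ccco1
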